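## The problem

Compound 33 is a linear sesquineolignan built from three C6C3 units joined through two 2-aryl-3-(hydroxymethyl)-2,3-dihydrobenzofurans. Guaiacyl ring A sits on C2 of ring B (O1–C2–C3–C3a–C7a, fused to arene C), and C5 of arene C carries C2' of ring D, the primed copy fused to arene E, whose C5' bears an (E)-3-hydroxypropenyl chain. Each heterocycle holds a trans pair of stereocentres, (2R,3S) and (2'R,3'S). Within a pair one centre can fix the other, but arene C insulates the two pairs, so each pair needs its own external source of chirality. Both C2–O1 bonds are benzylic to a para-oxygenated arene and can ionise in acid, the ring A phenol is oxidisable, and the cinnamyl alcohol is the most acid-labile group, so it has to appear after the last acidic operation. The phenol and the two primary alcohols need masks that survive boron Lewis acids, hydride, amide base and fluoride ion. The enabling feature is the substitution pattern of arenes C and E: the oxygen-bearing carbon C7a (C7a') is para to C5 (C5'), the carbon that carries the next unit, so an acceptor parked at C5 makes a fluoride at C7a displaceable by an alkoxide on C2. The repeating unit C3a–C3(CH2OH)–C2(OH)–aryl is also an aldol retron at the acyl oxidation level, so one fluoroarylacetyl building block can serve both rings.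

## Retrosynthesis

**Side chain (33 ⇐ 32 ⇐ 31 ⇐ 30).** The allylic alcohol is taken back to enoate 32 (C–O reduction level only), the three hydroxyls are masked as MOM ethers in 31, and the C=C bond is cut to aldehyde 30. Cutting here rather than at the aryl–vinyl bond keeps C5' as a carbonyl-level carbon, which the ring closure needs as its para acceptor. Deprotection is placed at the enoate, which is acid-stable, and not at the cinnamyl alcohol. The forward steps need E selectivity, acid that spares the benzylic ring ethers, and clean 1,2-reduction.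

**Aldehyde from nitrile (30 ⇐ 28, and 21 ⇐ 19).** Each C5 aldehyde is traced to a nitrile. An ester would also stabilise the anionic adduct of the ring closure, but it costs two redox steps per ring, can accept the alkoxide in an acyl transfer, and limits the choice of hydride for auxiliary removal. The nitrile is the stronger para acceptor, is inert to borohydride, and gives the aldehyde in one hydride step.

**Ring D (28 ⇐ 25).** The O1'–C7a' bond is cut, giving syn fluoro alcohol 25. Cutting the aryl C–O bond rather than C2'–O1' means the carbinol C–O bond is never broken, so the aldol stereochemistry passes into the ring with retention. The forward reaction needs only a fluoride para to the nitrile and a single free hydroxyl.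

**Second aldol (25 ⇐ 24 ⇐ 23 ⇐ 21 + 11).** The primary MOM ether is removed (24), the CH2OH is raised to the imide (23), and C2'–C3' is cut to aldehyde 21 and imide 11. This one C–C cut removes both ring D stereocentres and the whole arene E unit. The auxiliary must override the remote centres of 21.

**Ring B, the key cut (19 ⇐ 16).** The O1–C7a bond is cut as for ring D, leading to syn fluoro alcohol 16. The precursor is acyclic, and its two centres are those of an aldol adduct.

**First aldol (16 ⇐ 15 ⇐ 14 ⇐ 11 + 2).** This repeats the second-aldol logic: primary MOM ether off (15), alcohol back to imide (14), C2–C3 cut to imide 11 and MOM-vanillin 2, which comes from vanillin 1. MOM is chosen for the primary oxygen because the primary alkoxide could itself close a five-membered ring onto C7a; the mask must therefore be one that cannot migrate to the secondary alkoxide, which rules out silyl and acyl groups.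

**Imide (11 ⇐ 8 + 9; 8 ⇐ 7 ⇐ 6).** The N-acyl bond is cut to acid 8 and auxiliary 9. The aryl–CH2 bond is cut to aryl iodide 6 and an acetate enolate equivalent, with tert-butyl ester 7 as the orthogonal carrier. The coupling must take the iodide and leave the fluoride and nitrile.

**Fluoroarene (6 ⇐ 4 ⇐ 3).** The C–F bond is traced to an amino group and the C–I bond to C–H. In 4-amino-3-methoxybenzonitrile 3 the amino group first directs iodination to its only free ortho position and is then exchanged for fluorine, so the 1,2,3,5 pattern of arene C follows from a para-substituted aniline.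

## Roads not taken

**Alternative 1:** The cut is ring A–C2 together with C3–C3a. Aryllithium A1 adds to the boron atom of (E)-alkenyl boronate A2. Pd(OAc)2 (divalent palladium, reduced in the flask) with a MandyPhos ligand and NaOTf then brings in arene C bromide A3, and ring A shifts from boron to C2 while arene C bonds to C3, giving boronate A4; no ring closes.

- Merits: both centres are set by a catalyst, three fragments are joined at once, and no auxiliary is carried. In convergence and atom economy this road is better than the chosen one.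
- Weak points: A3 is an ortho-substituted, electron-rich bromide. The palladium alkyl at C3 has β-hydrogens on both sides. With the (E)-boronate, A4 has the relative configuration that an invertive O1–C2 closure would turn into the cis ring, so ring B would have to close through the ring A benzylic cation, and the C2 centre set by the catalyst is spent. The aryl chloride left for the second round must first be turned into an aryl-metal nucleophile.
- Comparison: the chosen plan uses a stoichiometric auxiliary and more functional-group steps, but the syn aldol of arylacetyl imides is a proven substrate class, and the closure of 16 to 19 is stereospecific because C2–O is never broken.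

**Alternative 2:** The cut is C2–C3 and C2'–C3' at once. Rh2(S-PTTL)4 (divalent rhodium) decomposes both diazo groups of bis(aryldiazoacetate) A5, each carbene carbon inserts into the benzylic ether C–H bond five atoms away, and DBU in the same flask epimerises the esters to give trans,trans triester A6.

- Merits: both rings and all four centres come from one catalytic step on a precursor made by simple etherifications, and one hydride step would then reduce all three esters. In step count this road is clearly ahead.
- Weak points: the two insertions are independent, so any lapse in catalyst fidelity at either site appears as a diastereomer of A6. The insertion is cis-selective, so the trans rings depend on enolising C3 and C3', each of which is β to an aryloxy leaving group; E1cB ring opening would erase C2 or C2', and the ring D phenoxide, para to the acrylate, is the better leaving group.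
- Comparison: the chosen plan is longer, but each pair of centres is made separately under auxiliary control, with diastereomers that can be purified, and the rings close at the alcohol oxidation level where C3–H is not acidic.

**Alternative 3:** The cut is C2'–C3' plus O1'–C2', joining two halves. Cs2CO3 releases o-quinone methide A9 from sulfone A7 and deprotonates sulfonium salt A8 (fragment 1, rings A and B complete). The carbanionic carbon adds to the methide carbon and the phenoxide displaces the sulfide, closing ring D to give bromide A10.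

- Merits: it is the most convergent of the four, ring D forms in one step with an inherent trans preference, and the bromide is a handle for the side chain.
- Weak points: the stereocentres of A8 are too far from the reacting carbon to control the absolute sense at C2'/C3', so a mixture of (2'R,3'S) and (2'S,3'R) isomers is expected unless a chiral sulfide is added. A9 carries β-hydrogens and can tautomerise to a vinyl phenol. A8 still requires an enantioselective synthesis of ring B.
- Comparison: the chosen plan is linear, but it controls both pairs of centres with one reagent and uses one reaction type for both rings. Alternative 3 would still need a method such as the chosen one to make its own fragment 1.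

Key step: step 10

Assumption: C5 and C5' are carried as nitriles (para acceptor for the fluoride displacement and latent aldehyde), and 4-amino-3-methoxybenzonitrile is taken to be commercially available.

## Route

Step 1
Reactants: 1 vanillin
Product: 2 3-methoxy-4-(methoxymethoxy)benzaldehyde
Conditions: MOMCl, i-Pr2NEt, CH2Cl2, 0 °C to rt
Reagents that add atoms: chloromethyl methyl ether, COCCl
Why: O-alkylation of the phenol by the reactive α-chloro ether gives the MOM acetal, which is inert to boron enolates, hydride, amide base and fluoride and is removed only by acid.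

Step 2
Reactants: 3 4-amino-3-methoxybenzonitrile
Product: 4 4-amino-3-iodo-5-methoxybenzonitrile
Conditions: NIS, CF3CO2H (cat.), MeCN, rt
Reagents that add atoms: N-iodosuccinimide, O=C1CCC(=O)N1I
Why: Electrophilic aromatic iodination; the amino group is the strongest donor, its para position is blocked by the nitrile and one ortho position by OMe, so iodine should enter the remaining ortho carbon.

Step 3
Reactants: 4 4-amino-3-iodo-5-methoxybenzonitrile
Product: 6 4-fluoro-3-iodo-5-methoxybenzonitrile, via arenediazonium tetrafluoroborate 5 (not isolated)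
Conditions: NOBF4, CH2Cl2, 0 °C; then solvent exchange to 1,2-dichlorobenzene, 120 °C
Reagents that add atoms: nitrosonium tetrafluoroborate, N#[O+].F[B-](F)(F)F
Why: Balz–Schiemann reaction: diazotisation by NO+ and thermal loss of N2 from the tetrafluoroborate, the aryl cation taking fluoride from BF4–; the fluorine position is fixed by the amino group it replaces, and iodide, nitrile and methyl ether are spectators.

Step 4
Reactants: 6 4-fluoro-3-iodo-5-methoxybenzonitrile
Product: 7 tert-butyl 2-(5-cyano-2-fluoro-3-methoxyphenyl)acetate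
Conditions: BrZnCH2CO2t-Bu (from BrCH2CO2t-Bu and Zn, THF), Pd2(dba)3 (zerovalent palladium, cat.), XPhos, THF, 50 °C
Reagents that add atoms: tert-butyl bromoacetate, CC(C)(C)OC(=O)CBr (used as its zinc reagent, CC(C)(C)OC(=O)C[Zn]Br)
Why: Negishi coupling of a Reformatsky reagent with the aryl iodide; oxidative addition at C–I is far faster than at C–F, the zinc enolate tolerates the nitrile, and the bulky biaryl phosphine promotes C(sp2)–C(sp3) reductive elimination.

Step 5
Reactants: 7 tert-butyl 2-(5-cyano-2-fluoro-3-methoxyphenyl)acetate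
Product: 8 2-(5-cyano-2-fluoro-3-methoxyphenyl)acetic acid
Conditions: CF3CO2H, CH2Cl2, rt
Reagents that add atoms: none
Why: Acidolysis of the tert-butyl ester (loss of the tert-butyl cation as isobutene) frees the acid without touching nitrile, fluoride or methyl ether.

Step 6
Reactants: 8 2-(5-cyano-2-fluoro-3-methoxyphenyl)acetic acid; 9 (R)-4-benzyl-2-oxazolidinone
Product: 11 (R)-4-benzyl-3-[2-(5-cyano-2-fluoro-3-methoxyphenyl)acetyl]oxazolidin-2-one, via mixed pivalic anhydride 10 (not isolated)
Conditions: t-BuCOCl, Et3N, THF, −20 °C; then 9, LiCl, −20 °C to rt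
Reagents that add atoms: none
Why: N-acylation of the oxazolidinone through the mixed anhydride, attacked at the less hindered arylacetyl carbonyl; the LiCl/Et3N variant avoids a strongly basic N-anion, which could form a ketene from the acidic arylacetyl unit or attack the activated fluoride.

Step 7
Reactants: 11 (R)-4-benzyl-3-[2-(5-cyano-2-fluoro-3-methoxyphenyl)acetyl]oxazolidin-2-one; 2 3-methoxy-4-(methoxymethoxy)benzaldehyde
Product: 14 (R)-4-benzyl-3-[(2R,3R)-2-(5-cyano-2-fluoro-3-methoxyphenyl)-3-hydroxy-3-[3-methoxy-4-(methoxymethoxy)phenyl]propanoyl]oxazolidin-2-one, via boron enolate 12 (not isolated), via boron aldolate 13 (not isolated)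
Conditions: n-Bu2BOTf, i-Pr2NEt, CH2Cl2, −78 to 0 °C; then 2, −78 to 0 °C; pH 7 buffer, MeOH, 30% H2O2, 0 °C
Reagents that add atoms: none
Why: Evans syn-aldol: soft enolisation gives the Z boron enolate 12, which should add to 2 through a chair Zimmerman–Traxler transition state on the face away from the benzyl group of the dipole-opposed auxiliary, giving boron aldolate 13. This sets both new centres as (2R,3R), the syn arrangement of α-aryl and hydroxyl; the buffered oxidative work-up only cleaves the O–B bond of 13.

Step 8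
Reactants: 14 syn aldol adduct (2R,3R)
Product: 15 3-{(1R,2S)-1,3-dihydroxy-1-[3-methoxy-4-(methoxymethoxy)phenyl]propan-2-yl}-4-fluoro-5-methoxybenzonitrile
Conditions: NaBH4, THF/H2O (4:1), 0 °C to rt
Reagents that add atoms: none
Why: Reductive cleavage of the N-acyloxazolidinone by borohydride (hydride adds to the exocyclic carbonyl, the auxiliary leaves, and the aldehyde is reduced further); nitrile and aryl fluoride are inert and no stereocentre is touched, the descriptor at the α-carbon changing only through CIP priorities.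

Step 9
Reactants: 15 diol (1R,2S)
Product: 16 4-fluoro-3-{(1R,2S)-1-hydroxy-3-(methoxymethoxy)-1-[3-methoxy-4-(methoxymethoxy)phenyl]propan-2-yl}-5-methoxybenzonitrile
Conditions: MOMCl (1.1 equiv), i-Pr2NEt, CH2Cl2, −20 to 0 °C
Reagents that add atoms: chloromethyl methyl ether, COCCl
Why: Selective O-alkylation of the primary hydroxyl, which is far more accessible than the secondary benzylic one flanked by two aryl-bearing carbons. The acetal cannot migrate to the neighbouring alkoxide in step 10, where a free primary alkoxide would itself close a five-membered ring onto C7a.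

Step 10
Reactants: 16 syn fluoro alcohol (1R,2S)
Product: 19 (2R,3S)-7-methoxy-3-[(methoxymethoxy)methyl]-2-[3-methoxy-4-(methoxymethoxy)phenyl]-2,3-dihydrobenzofuran-5-carbonitrile, via potassium alkoxide 17 (not isolated), via Meisenheimer adduct 18 (not isolated)
Conditions: KN(SiMe3)2 (1.05 equiv), THF, −78 °C to rt (45 °C if needed)
Reagents that add atoms: none
Why: KN(SiMe3)2 deprotonates the C2 hydroxyl of 16 to alkoxide 17; the oxygen adds to the fluorine-bearing carbon C7a to give Meisenheimer adduct 18, whose charge is delocalised onto C5 and the para nitrile, and loss of fluoride restores arene C (addition–elimination, SNAr). The closest known reaction type is the intramolecular SNAr O-arylation of 2-(2-fluoroaryl)ethanol alkoxides on 4-fluorobenzonitrile- or 4-fluorobenzoate-type rings to give 2,3-dihydrobenzofurans. Ring B closes in the 5-exo-trig mode: C7a is a member of the new ring and the C7a=C7 π bond that takes up the electrons lies outside it. No stereocentre is formed; C2 and C3 come from the aldol, the C2–O bond is never broken, and C3–H (benzylic, meta to the nitrile, no adjacent carbonyl) is not acidic enough to be removed, so the syn alcohol should be converted with retention into the trans (2R,3S) ring. The step needs site selectivity (attack at C7a only) and chemoselectivity (the secondary alkoxide as the only nucleophile). The tether allows nothing but ipso attack, the primary oxygen is capped by a group that cannot migrate, and one equivalent of amide base is consumed by proton transfer before it can add to the nitrile. The methoxy group ortho to fluorine slows the addition, which is why the stronger nitrile acceptor and a potassium counter-ion are used.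

Step 11
Reactants: 19 ring B nitrile (2R,3S)
Product: 21 (2R,3S)-7-methoxy-3-[(methoxymethoxy)methyl]-2-[3-methoxy-4-(methoxymethoxy)phenyl]-2,3-dihydrobenzofuran-5-carbaldehyde, via N-aluminio aldimine 20 (not isolated)
Conditions: i-Bu2AlH (1.3 equiv), toluene/CH2Cl2, −78 °C; then aq. KNaC4H4O6, aq. citric acid, 0 °C
Reagents that add atoms: water, O
Why: Partial reduction of the nitrile by i-Bu2AlH stops at the N-aluminio aldimine 20, which is hydrolysed on work-up to the aldehyde; acetals, aryl ethers and the benzylic ring ether are inert to the hydride at low temperature.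

Step 12
Reactants: 11 (R)-4-benzyl-3-[2-(5-cyano-2-fluoro-3-methoxyphenyl)acetyl]oxazolidin-2-one; 21 ring B aldehyde (2R,3S)
Product: 23 (R)-4-benzyl-3-[(2R,3R)-2-(5-cyano-2-fluoro-3-methoxyphenyl)-3-hydroxy-3-{(2R,3S)-7-methoxy-3-[(methoxymethoxy)methyl]-2-[3-methoxy-4-(methoxymethoxy)phenyl]-2,3-dihydrobenzofuran-5-yl}propanoyl]oxazolidin-2-one, via boron aldolate 22 (not isolated)
Conditions: n-Bu2BOTf, i-Pr2NEt, CH2Cl2, −78 to 0 °C; then 21, −78 to 0 °C; pH 7 buffer, MeOH, 30% H2O2, 0 °C
Reagents that add atoms: none
Why: Second Evans syn-aldol: imide 11 is enolised once more to the Z boron enolate 12, exactly as in step 7 where that species is numbered, and its addition to 21 gives boron aldolate 22, whose O–B bond the oxidative work-up cleaves. The auxiliary should override the remote centres of 21 (reagent control) and set the (2R,3R) pair that becomes C3' and C2'.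

Step 13
Reactants: 23 second syn aldol adduct
Product: 24 3-[(1R,2S)-1,3-dihydroxy-1-{(2R,3S)-7-methoxy-3-[(methoxymethoxy)methyl]-2-[3-methoxy-4-(methoxymethoxy)phenyl]-2,3-dihydrobenzofuran-5-yl}propan-2-yl]-4-fluoro-5-methoxybenzonitrile
Conditions: NaBH4, THF/H2O (4:1), 0 °C to rt
Reagents that add atoms: none
Why: Reductive cleavage of the N-acyloxazolidinone as in step 8; nitrile, fluoride, acetals and ring B are inert to borohydride.

Step 14
Reactants: 24 second diol
Product: 25 4-fluoro-3-[(1R,2S)-1-hydroxy-3-(methoxymethoxy)-1-{(2R,3S)-7-methoxy-3-[(methoxymethoxy)methyl]-2-[3-methoxy-4-(methoxymethoxy)phenyl]-2,3-dihydrobenzofuran-5-yl}propan-2-yl]-5-methoxybenzonitrile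
Conditions: MOMCl (1.1 equiv), i-Pr2NEt, CH2Cl2, −20 to 0 °C
Reagents that add atoms: chloromethyl methyl ether, COCCl
Why: Selective O-alkylation of the primary hydroxyl as in step 9, leaving the hindered benzylic hydroxyl free for ring closure.

Step 15
Reactants: 25 second syn fluoro alcohol
Product: 28 (2R,3S)-7-methoxy-3-[(methoxymethoxy)methyl]-2-{(2R,3S)-7-methoxy-3-[(methoxymethoxy)methyl]-2-[3-methoxy-4-(methoxymethoxy)phenyl]-2,3-dihydrobenzofuran-5-yl}-2,3-dihydrobenzofuran-5-carbonitrile, via potassium alkoxide 26 (not isolated), via Meisenheimer adduct 27 (not isolated)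
Conditions: KN(SiMe3)2 (1.05 equiv), THF, −78 °C to rt (45 °C if needed)
Reagents that add atoms: none
Why: Intramolecular SNAr as in step 10: the C2' alkoxide adds to C7a' para to the nitrile and fluoride leaves, closing ring D 5-exo-trig with retention at C2' and C3'; ring B has no acidic site and is a spectator.

Step 16
Reactants: 28 ring D nitrile
Product: 30 (2R,3S)-7-methoxy-3-[(methoxymethoxy)methyl]-2-{(2R,3S)-7-methoxy-3-[(methoxymethoxy)methyl]-2-[3-methoxy-4-(methoxymethoxy)phenyl]-2,3-dihydrobenzofuran-5-yl}-2,3-dihydrobenzofuran-5-carbaldehyde, via N-aluminio aldimine 29 (not isolated)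
Conditions: i-Bu2AlH (1.3 equiv), toluene/CH2Cl2, −78 °C; then aq. KNaC4H4O6, aq. citric acid, 0 °C
Reagents that add atoms: water, O
Why: Partial hydride reduction of the nitrile to the aldimine and hydrolysis, as in step 11.

Step 17
Reactants: 30 ring D aldehyde
Product: 31 methyl (E)-3-[(2R,3S)-7-methoxy-3-[(methoxymethoxy)methyl]-2-{(2R,3S)-7-methoxy-3-[(methoxymethoxy)methyl]-2-[3-methoxy-4-(methoxymethoxy)phenyl]-2,3-dihydrobenzofuran-5-yl}-2,3-dihydrobenzofuran-5-yl]prop-2-enoate
Conditions: Ph3P=CHCO2Me, toluene, 80 °C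
Reagents that add atoms: methyl (triphenylphosphoranylidene)acetate, COC(=O)C=P(c1ccccc1)(c1ccccc1)c1ccccc1
Why: Wittig olefination with a stabilised ylide, which gives the E alkene selectively; the neutral conditions leave acetals and stereocentres untouched.

Step 18
Reactants: 31 protected enoate
Product: 32 methyl (E)-3-[(2R,3S)-2-{(2R,3S)-2-(4-hydroxy-3-methoxyphenyl)-3-(hydroxymethyl)-7-methoxy-2,3-dihydrobenzofuran-5-yl}-3-(hydroxymethyl)-7-methoxy-2,3-dihydrobenzofuran-5-yl]prop-2-enoate
Conditions: 3 M HCl (aq.), MeOH/THF, 45 °C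
Reagents that add atoms: none
Why: Acid-catalysed acetal exchange with methanol removes the phenolic and both aliphatic MOM groups as dimethoxymethane. It is done at the enoate stage because the conjugated methyl ester is acid-stable and matches the solvent, whereas the cinnamyl alcohol of the target would ionise.

Step 19
Reactants: 32 triol enoate
Product: 33 (E)-3-[(2R,3S)-2-{(2R,3S)-2-(4-hydroxy-3-methoxyphenyl)-3-(hydroxymethyl)-7-methoxy-2,3-dihydrobenzofuran-5-yl}-3-(hydroxymethyl)-7-methoxy-2,3-dihydrobenzofuran-5-yl]prop-2-en-1-ol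
Conditions: i-Bu2AlH (excess), THF, −78 to −20 °C; then aq. KNaC4H4O6
Reagents that add atoms: none
Why: 1,2-Reduction of the α,β-unsaturated ester by i-Bu2AlH gives the allylic alcohol without conjugate reduction; the three hydroxyls consume hydride as aluminium alkoxides and are released on the neutral tartrate work-up, so the product never meets acid.

## Compound list

1 | vanillin (4-hydroxy-3-methoxybenzaldehyde) | COc1cc(C=O)ccc1O | starting material
2 | 3-methoxy-4-(methoxymethoxy)benzaldehyde | COCOc1ccc(C=O)cc1OC | intermediate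
3 | 4-amino-3-methoxybenzonitrile | COc1cc(C#N)ccc1N | starting material
4 | 4-amino-3-iodo-5-methoxybenzonitrile | COc1cc(C#N)cc(I)c1N | intermediate
5 | 4-cyano-2-iodo-6-methoxybenzenediazonium tetrafluoroborate (formed in the flask) | COc1cc(C#N)cc(I)c1[N+]#N.F[B-](F)(F)F | intermediate
6 | 4-fluoro-3-iodo-5-methoxybenzonitrile | COc1cc(C#N)cc(I)c1F | intermediate
7 | tert-butyl 2-(5-cyano-2-fluoro-3-methoxyphenyl)acetate | COc1cc(C#N)cc(CC(=O)OC(C)(C)C)c1F | intermediate
8 | 2-(5-cyano-2-fluoro-3-methoxyphenyl)acetic acid | COc1cc(C#N)cc(CC(=O)O)c1F | intermediate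
9 | (R)-4-benzyl-2-oxazolidinone | O=C1OC[C@@H](Cc2ccccc2)N1 | starting material
10 | 2-(5-cyano-2-fluoro-3-methoxyphenyl)acetic pivalic anhydride (formed in the flask) | COc1cc(C#N)cc(CC(=O)OC(=O)C(C)(C)C)c1F | intermediate
11 | (R)-4-benzyl-3-[2-(5-cyano-2-fluoro-3-methoxyphenyl)acetyl]oxazolidin-2-one | COc1cc(C#N)cc(CC(=O)N2[C@H](Cc3ccccc3)COC2=O)c1F | intermediate
12 | (R)-4-benzyl-3-[(Z)-1-(dibutylboryloxy)-2-(5-cyano-2-fluoro-3-methoxyphenyl)ethenyl]oxazolidin-2-one (Z boron enolate, formed in the flask) | COc1cc(C#N)cc(/C=C(\OB(CCCC)CCCC)N2[C@H](Cc3ccccc3)COC2=O)c1F | intermediate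
13 | (R)-4-benzyl-3-[(2R,3R)-2-(5-cyano-2-fluoro-3-methoxyphenyl)-3-(dibutylboryloxy)-3-[3-methoxy-4-(methoxymethoxy)phenyl]propanoyl]oxazolidin-2-one (dibutylboron aldolate of 14, formed in the flask) | COCOc1ccc(cc1OC)[C@H](OB(CCCC)CCCC)[C@@H](c1cc(C#N)cc(OC)c1F)C(=O)N1[C@H](Cc2ccccc2)COC1=O | intermediate
14 | (R)-4-benzyl-3-[(2R,3R)-2-(5-cyano-2-fluoro-3-methoxyphenyl)-3-hydroxy-3-[3-methoxy-4-(methoxymethoxy)phenyl]propanoyl]oxazolidin-2-one | COCOc1ccc(cc1OC)[C@H](O)[C@@H](c1cc(C#N)cc(OC)c1F)C(=O)N1[C@H](Cc2ccccc2)COC1=O | intermediate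
15 | 3-{(1R,2S)-1,3-dihydroxy-1-[3-methoxy-4-(methoxymethoxy)phenyl]propan-2-yl}-4-fluoro-5-methoxybenzonitrile | COCOc1ccc(cc1OC)[C@H](O)[C@@H](c1cc(C#N)cc(OC)c1F)CO | intermediate
16 | 4-fluoro-3-{(1R,2S)-1-hydroxy-3-(methoxymethoxy)-1-[3-methoxy-4-(methoxymethoxy)phenyl]propan-2-yl}-5-methoxybenzonitrile (syn fluoro alcohol) | COCOc1ccc(cc1OC)[C@H](O)[C@@H](c1cc(C#N)cc(OC)c1F)COCOC | intermediate
17 | potassium alkoxide of 16 (formed in the flask) | COCOc1ccc(cc1OC)[C@H]([O-])[C@@H](c1cc(C#N)cc(OC)c1F)COCOC.[K+] | intermediate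
18 | Meisenheimer adduct of 17, potassium salt: ring B closed (2R,3S), C7a sp3 with F and O1 (its configuration not defined), charge drawn on the nitrile nitrogen (formed in the flask) | COCOc1ccc(cc1OC)[C@@H]1OC2(F)C(OC)=CC(=C=[N-])C=C2[C@H]1COCOC.[K+] | intermediate
19 | (2R,3S)-7-methoxy-3-[(methoxymethoxy)methyl]-2-[3-methoxy-4-(methoxymethoxy)phenyl]-2,3-dihydrobenzofuran-5-carbonitrile | COCOc1ccc(cc1OC)[C@@H]1Oc2c(OC)cc(C#N)cc2[C@H]1COCOC | intermediate
20 | N-(diisobutylaluminio)aldimine from 19, (2R,3S) (formed in the flask) | COCOc1ccc(cc1OC)[C@@H]1Oc2c(OC)cc(C=N[Al](CC(C)C)CC(C)C)cc2[C@H]1COCOC | intermediate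
21 | (2R,3S)-7-methoxy-3-[(methoxymethoxy)methyl]-2-[3-methoxy-4-(methoxymethoxy)phenyl]-2,3-dihydrobenzofuran-5-carbaldehyde | COCOc1ccc(cc1OC)[C@@H]1Oc2c(OC)cc(C=O)cc2[C@H]1COCOC | intermediate
22 | (R)-4-benzyl-3-[(2R,3R)-2-(5-cyano-2-fluoro-3-methoxyphenyl)-3-(dibutylboryloxy)-3-{(2R,3S)-7-methoxy-3-[(methoxymethoxy)methyl]-2-[3-methoxy-4-(methoxymethoxy)phenyl]-2,3-dihydrobenzofuran-5-yl}propanoyl]oxazolidin-2-one (dibutylboron aldolate of 23, formed in the flask) | COCOc1ccc(cc1OC)[C@@H]1Oc2c(OC)cc(cc2[C@H]1COCOC)[C@H](OB(CCCC)CCCC)[C@@H](c1cc(C#N)cc(OC)c1F)C(=O)N1[C@H](Cc2ccccc2)COC1=O | intermediate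
23 | (R)-4-benzyl-3-[(2R,3R)-2-(5-cyano-2-fluoro-3-methoxyphenyl)-3-hydroxy-3-{(2R,3S)-7-methoxy-3-[(methoxymethoxy)methyl]-2-[3-methoxy-4-(methoxymethoxy)phenyl]-2,3-dihydrobenzofuran-5-yl}propanoyl]oxazolidin-2-one | COCOc1ccc(cc1OC)[C@@H]1Oc2c(OC)cc(cc2[C@H]1COCOC)[C@H](O)[C@@H](c1cc(C#N)cc(OC)c1F)C(=O)N1[C@H](Cc2ccccc2)COC1=O | intermediate
24 | 3-[(1R,2S)-1,3-dihydroxy-1-{(2R,3S)-7-methoxy-3-[(methoxymethoxy)methyl]-2-[3-methoxy-4-(methoxymethoxy)phenyl]-2,3-dihydrobenzofuran-5-yl}propan-2-yl]-4-fluoro-5-methoxybenzonitrile | COCOc1ccc(cc1OC)[C@@H]1Oc2c(OC)cc(cc2[C@H]1COCOC)[C@H](O)[C@@H](c1cc(C#N)cc(OC)c1F)CO | intermediate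
25 | 4-fluoro-3-[(1R,2S)-1-hydroxy-3-(methoxymethoxy)-1-{(2R,3S)-7-methoxy-3-[(methoxymethoxy)methyl]-2-[3-methoxy-4-(methoxymethoxy)phenyl]-2,3-dihydrobenzofuran-5-yl}propan-2-yl]-5-methoxybenzonitrile | COCOc1ccc(cc1OC)[C@@H]1Oc2c(OC)cc(cc2[C@H]1COCOC)[C@H](O)[C@@H](c1cc(C#N)cc(OC)c1F)COCOC | intermediate
26 | potassium alkoxide of 25 (formed in the flask) | COCOc1ccc(cc1OC)[C@@H]1Oc2c(OC)cc(cc2[C@H]1COCOC)[C@H]([O-])[C@@H](c1cc(C#N)cc(OC)c1F)COCOC.[K+] | intermediate
27 | Meisenheimer adduct of 26, potassium salt: ring D closed (2'R,3'S), C7a' sp3 with F and O1' (its configuration not defined), charge drawn on the nitrile nitrogen (formed in the flask) | COCOc1ccc(cc1OC)[C@@H]1Oc2c(OC)cc(cc2[C@H]1COCOC)[C@@H]1OC2(F)C(OC)=CC(=C=[N-])C=C2[C@H]1COCOC.[K+] | intermediate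
28 | (2R,3S)-7-methoxy-3-[(methoxymethoxy)methyl]-2-{(2R,3S)-7-methoxy-3-[(methoxymethoxy)methyl]-2-[3-methoxy-4-(methoxymethoxy)phenyl]-2,3-dihydrobenzofuran-5-yl}-2,3-dihydrobenzofuran-5-carbonitrile | COCOc1ccc(cc1OC)[C@@H]1Oc2c(OC)cc(cc2[C@H]1COCOC)[C@@H]1Oc2c(OC)cc(C#N)cc2[C@H]1COCOC | intermediate
29 | N-(diisobutylaluminio)aldimine from 28, (2R,3S,2'R,3'S) (formed in the flask) | COCOc1ccc(cc1OC)[C@@H]1Oc2c(OC)cc(cc2[C@H]1COCOC)[C@@H]1Oc2c(OC)cc(C=N[Al](CC(C)C)CC(C)C)cc2[C@H]1COCOC | intermediate
30 | (2R,3S)-7-methoxy-3-[(methoxymethoxy)methyl]-2-{(2R,3S)-7-methoxy-3-[(methoxymethoxy)methyl]-2-[3-methoxy-4-(methoxymethoxy)phenyl]-2,3-dihydrobenzofuran-5-yl}-2,3-dihydrobenzofuran-5-carbaldehyde | COCOc1ccc(cc1OC)[C@@H]1Oc2c(OC)cc(cc2[C@H]1COCOC)[C@@H]1Oc2c(OC)cc(C=O)cc2[C@H]1COCOC | intermediate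
31 | methyl (E)-3-[(2R,3S)-7-methoxy-3-[(methoxymethoxy)methyl]-2-{(2R,3S)-7-methoxy-3-[(methoxymethoxy)methyl]-2-[3-methoxy-4-(methoxymethoxy)phenyl]-2,3-dihydrobenzofuran-5-yl}-2,3-dihydrobenzofuran-5-yl]prop-2-enoate | COCOc1ccc(cc1OC)[C@@H]1Oc2c(OC)cc(cc2[C@H]1COCOC)[C@@H]1Oc2c(OC)cc(/C=C/C(=O)OC)cc2[C@H]1COCOC | intermediate
32 | methyl (E)-3-[(2R,3S)-2-{(2R,3S)-2-(4-hydroxy-3-methoxyphenyl)-3-(hydroxymethyl)-7-methoxy-2,3-dihydrobenzofuran-5-yl}-3-(hydroxymethyl)-7-methoxy-2,3-dihydrobenzofuran-5-yl]prop-2-enoate | COc1cc(ccc1O)[C@@H]1Oc2c(OC)cc(cc2[C@H]1CO)[C@@H]1Oc2c(OC)cc(/C=C/C(=O)OC)cc2[C@H]1CO | intermediate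
33 | (E)-3-[(2R,3S)-2-{(2R,3S)-2-(4-hydroxy-3-methoxyphenyl)-3-(hydroxymethyl)-7-methoxy-2,3-dihydrobenzofuran-5-yl}-3-(hydroxymethyl)-7-methoxy-2,3-dihydrobenzofuran-5-yl]prop-2-en-1-ol (CNP0250921.1) | COc1cc([C@@H]2Oc3c(OC)cc([C@@H]4Oc5c(OC)cc(/C=C/CO)cc5[C@H]4CO)cc3[C@H]2CO)ccc1O | target

## Step count and least certain steps

Total: 19 steps. Longest linear sequence: 18 steps (steps 2 to 19, from 3 to 33); step 1 is the only operation off the main line.

**Step 10 (key step; step 15 is the same reaction on 25).**
- Risk: slow ipso addition. The methoxy group ortho to fluorine crowds C7a and donates into it, so the closure may need warming, and at that point addition of the alkoxide or of residual amide base to the nitrile, or intermolecular arylation, could compete.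
- Fallback (sets out from 4, returns at 19): change the leaving group and form O1–C7a by copper catalysis. Sandmeyer bromination of 4 (t-BuONO, CuBr2, MeCN) would give 4-bromo-3-iodo-5-methoxybenzonitrile F1. Only the iodide should undergo the Negishi coupling of step 4, giving tert-butyl 2-(2-bromo-5-cyano-3-methoxyphenyl)acetate F2. The operations of steps 5 to 9 would then lead through 2-(2-bromo-5-cyano-3-methoxyphenyl)acetic acid F3, its (R)-4-benzyloxazolidinone imide F4, the syn aldol adduct with aldehyde 2 F5 and the bromo diol F6 to the bromo alcohol with the primary MOM ether F7. Intramolecular Ullmann-type O-arylation of F7 (CuI, 1,10-phenanthroline, Cs2CO3, toluene, 110 °C) also leaves the C2–O bond intact and should give 19.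

**Step 3.**
- Risk: thermal dediazoniation diverted into reduction, loss of iodine or tar formation instead of fluoride capture, which is common for crowded, electron-poor diazonium salts.
- Fallback (from 4, returns at 6): Sandmeyer chlorination of 4 (t-BuONO, CuCl2, MeCN, 60 °C) would give 4-chloro-3-iodo-5-methoxybenzonitrile F8. Halogen exchange (spray-dried KF, Ph4PBr, sulfolane, 180 °C) should then replace only the chloride, which is para to the nitrile; the iodide is meta and not activated.

**Step 8 (and its repeat, step 13).**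
- Risk: retro-aldol fragmentation of the β-hydroxy imide and epimerisation at the acidic α-aryl carbon under the basic aqueous borohydride, followed in step 9 by incomplete discrimination between the two hydroxyls.
- Fallback (from 14, returns at 16): silylate the secondary hydroxyl (TBSOTf, 2,6-lutidine, CH2Cl2, −78 °C) to the tert-butyldimethylsilyl ether of 14 F9, which cannot fragment. Reduce with LiBH4/MeOH in THF to the primary alcohol with the silyl ether retained F10. Alkylate with MOMCl/i-Pr2NEt to the MOM silyl bis-ether F11. Remove silicon with Bu4NF buffered by AcOH (THF, 0 °C) to reach 16. This costs two extra steps and removes the selectivity question of step 9.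

**Step 18.**
- Risk: acid-promoted ionisation of the benzylic C2–O1 and C2'–O1' bonds with methanolysis or loss of the trans relationship, before the two slower aliphatic acetals are fully cleaved.
- Fallback (from 28, returns at 32): move the deprotection ahead of any carbonyl group and use a Lewis acid with a soft nucleophile. ZnBr2/n-PrSH (CH2Cl2, 0 °C) on 28 would give the triol nitrile F12. Excess i-Bu2AlH followed by hydrolysis would give the triol aldehyde F13. The Wittig reaction of step 17 on F13 leads to 32.

## Further compounds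

F1 | step 10 | 4-bromo-3-iodo-5-methoxybenzonitrile | COc1cc(C#N)cc(I)c1Br
F2 | step 10 | tert-butyl 2-(2-bromo-5-cyano-3-methoxyphenyl)acetate | COc1cc(C#N)cc(CC(=O)OC(C)(C)C)c1Br
F3 | step 10 | 2-(2-bromo-5-cyano-3-methoxyphenyl)acetic acid | COc1cc(C#N)cc(CC(=O)O)c1Br
F4 | step 10 | (R)-4-benzyl-3-[2-(2-bromo-5-cyano-3-methoxyphenyl)acetyl]oxazolidin-2-one | COc1cc(C#N)cc(CC(=O)N2[C@H](Cc3ccccc3)COC2=O)c1Br
F5 | step 10 | (R)-4-benzyl-3-[(2R,3R)-2-(2-bromo-5-cyano-3-methoxyphenyl)-3-hydroxy-3-[3-methoxy-4-(methoxymethoxy)phenyl]propanoyl]oxazolidin-2-one | COCOc1ccc(cc1OC)[C@H](O)[C@@H](c1cc(C#N)cc(OC)c1Br)C(=O)N1[C@H](Cc2ccccc2)COC1=O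
F6 | step 10 | 4-bromo-3-{(1R,2S)-1,3-dihydroxy-1-[3-methoxy-4-(methoxymethoxy)phenyl]propan-2-yl}-5-methoxybenzonitrile | COCOc1ccc(cc1OC)[C@H](O)[C@@H](c1cc(C#N)cc(OC)c1Br)CO
F7 | step 10 | 4-bromo-3-{(1R,2S)-1-hydroxy-3-(methoxymethoxy)-1-[3-methoxy-4-(methoxymethoxy)phenyl]propan-2-yl}-5-methoxybenzonitrile | COCOc1ccc(cc1OC)[C@H](O)[C@@H](c1cc(C#N)cc(OC)c1Br)COCOC
F8 | step 3 | 4-chloro-3-iodo-5-methoxybenzonitrile | COc1cc(C#N)cc(I)c1Cl
F9 | step 8 | (R)-4-benzyl-3-[(2R,3R)-3-(tert-butyldimethylsilyloxy)-2-(5-cyano-2-fluoro-3-methoxyphenyl)-3-[3-methoxy-4-(methoxymethoxy)phenyl]propanoyl]oxazolidin-2-one | COCOc1ccc(cc1OC)[C@H](O[Si](C)(C)C(C)(C)C)[C@@H](c1cc(C#N)cc(OC)c1F)C(=O)N1[C@H](Cc2ccccc2)COC1=O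
F10 | step 8 | 3-{(1R,2S)-1-(tert-butyldimethylsilyloxy)-3-hydroxy-1-[3-methoxy-4-(methoxymethoxy)phenyl]propan-2-yl}-4-fluoro-5-methoxybenzonitrile | COCOc1ccc(cc1OC)[C@H](O[Si](C)(C)C(C)(C)C)[C@@H](c1cc(C#N)cc(OC)c1F)CO
F11 | step 8 | 3-{(1R,2S)-1-(tert-butyldimethylsilyloxy)-3-(methoxymethoxy)-1-[3-methoxy-4-(methoxymethoxy)phenyl]propan-2-yl}-4-fluoro-5-methoxybenzonitrile | COCOc1ccc(cc1OC)[C@H](O[Si](C)(C)C(C)(C)C)[C@@H](c1cc(C#N)cc(OC)c1F)COCOC
F12 | step 18 | (2R,3S)-2-{(2R,3S)-2-(4-hydroxy-3-methoxyphenyl)-3-(hydroxymethyl)-7-methoxy-2,3-dihydrobenzofuran-5-yl}-3-(hydroxymethyl)-7-methoxy-2,3-dihydrobenzofuran-5-carbonitrile | COc1cc(ccc1O)[C@@H]1Oc2c(OC)cc(cc2[C@H]1CO)[C@@H]1Oc2c(OC)cc(C#N)cc2[C@H]1CO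
F13 | step 18 | (2R,3S)-2-{(2R,3S)-2-(4-hydroxy-3-methoxyphenyl)-3-(hydroxymethyl)-7-methoxy-2,3-dihydrobenzofuran-5-yl}-3-(hydroxymethyl)-7-methoxy-2,3-dihydrobenzofuran-5-carbaldehyde | COc1cc(ccc1O)[C@@H]1Oc2c(OC)cc(cc2[C@H]1CO)[C@@H]1Oc2c(OC)cc(C=O)cc2[C@H]1CO
A1 | alternative 1 | [3-methoxy-4-(methoxymethoxy)phenyl]lithium | [Li]c1ccc(OCOC)c(OC)c1
A2 | alternative 1 | (E)-tert-butyldimethyl{[3-(4,4,5,5-tetramethyl-1,3,2-dioxaborolan-2-yl)prop-2-en-1-yl]oxy}silane | CC(C)(C)[Si](C)(C)OC/C=C/B1OC(C)(C)C(C)(C)O1
A3 | alternative 1 | 1-bromo-5-chloro-3-methoxy-2-(methoxymethoxy)benzene | COCOc1c(Br)cc(Cl)cc1OC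
A4 | alternative 1 | secondary benzylic pinacol boronate carrying ring A on the boron-bearing carbon and arene C plus CH2OTBS on the next carbon (configuration as in the SMILES) | COCOc1ccc(cc1OC)[C@H](B1OC(C)(C)C(C)(C)O1)[C@@H](c1cc(Cl)cc(OC)c1OCOC)CO[Si](C)(C)C(C)(C)C
A5 | alternative 2 | acyclic bis(aryldiazoacetate): ring A benzyl ether of arene C and arene C benzyl ether of arene E, each arene bearing a methyl diazoacetate ortho to the ether oxygen | COc1cc(COc2c(OC)cc(COc3c(OC)cc(/C=C/C(=O)OC)cc3C(=[N+]=[N-])C(=O)OC)cc2C(=[N+]=[N-])C(=O)OC)ccc1O[Si](C(C)C)(C(C)C)C(C)C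
A6 | alternative 2 | trans,trans triester after epimerisation (ring A phenol as its triisopropylsilyl ether) | COc1cc([C@@H]2Oc3c(OC)cc([C@@H]4Oc5c(OC)cc(/C=C/C(=O)OC)cc5[C@H]4C(=O)OC)cc3[C@H]2C(=O)OC)ccc1O[Si](C(C)C)(C(C)C)C(C)C
A7 | alternative 3 | 4-bromo-2-[2-(tert-butyldimethylsilyloxy)-1-tosylethyl]-6-methoxyphenol (racemic at the sulfone carbon) | COc1cc(Br)cc(C(CO[Si](C)(C)C(C)(C)C)S(=O)(=O)c2ccc(C)cc2)c1O
A8 | alternative 3 | fragment 1 sulfonium salt: (2R,3S) ring A–ring B unit with a (tetrahydrothiophenium-1-yl)methyl group at C5, bromide | COCOc1ccc(cc1OC)[C@@H]1Oc2c(OC)cc(C[S+]3CCCC3)cc2[C@H]1CO[Si](C)(C)C(C)(C)C.[Br-]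
A9 | alternative 3 | arene E o-quinone methide: 4-bromo-6-[2-(tert-butyldimethylsilyloxy)ethylidene]-2-methoxycyclohexa-2,4-dien-1-one | COC1=CC(Br)=CC(=CCO[Si](C)(C)C(C)(C)C)C1=O
A10 | alternative 3 | protected bis(dihydrobenzofuran) bromide (2R,3S,2'R,3'S) | COc1cc([C@@H]2Oc3c(OC)cc([C@@H]4Oc5c(OC)cc(Br)cc5[C@H]4CO[Si](C)(C)C(C)(C)C)cc3[C@H]2CO[Si](C)(C)C(C)(C)C)ccc1OCOC
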